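**Retrosynthetic overview**

1. Numbering: ring A is C1 (OMe), C2 (Cl), C3 (Me), C4 (Br), C5 (OH), C6 (carries the ketone); ring B is C1′ (ketone), C2′ (CHO), C3′ and C5′ (OH), C6′ (prenyl). The route rests on ring A being a 2-substituted 3-methoxyphenol (C5–OH, C6 carbon substituent, C1–OMe) with Cl at C2 and Me at C3, which is the pattern a vinylketene and an alkoxyalkyne give; C4, ortho to the new OH, stays open for bromine.
2. Target 30 ⇐ ketone 29 (acidic unmasking of the C2′ aldehyde and the two phenols) ⇐ oxidation, desilylation and C4 bromination ⇐ phenol 26.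
3. Ring A of 26 ⇐ benzannulation of 2-chloro-3-methylcyclobutenone 21 with methoxyalkyne 17, forming C5–C6 and C1–C2 (C4–C5 is broken and re-formed); ring A is the only ring built, ring B is bought as an arene.
4. 17 ⇐ ring B aldehyde 13 + lithium methoxyacetylide; 13 ⇐ methyl 3,5-dihydroxybenzoate via a 2,6-dibromide and two bromine–lithium exchanges (prenyl, then formyl).
5. 21 ⇐ propyne + dichloroketene, then allylic chloride shift and zinc removal of the sp3 chlorine.

Key step: step 14

Remark: the target has no stereocenter; the carbinol carbon of 16, 17 and 23–28 (and C4 of 20 and 23) is carried as a racemate and is erased in step 17.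

**Route**

Step 1
Reactants: 1 methyl 3,5-dihydroxybenzoate
Product: 2 methyl 3,5-bis(methoxymethoxy)benzoate
Conditions: MOMCl (2.5 equiv), i-Pr2NEt (3 equiv), CH2Cl2, 0 °C → rt
Reagents that add atoms: chloromethyl methyl ether (MOMCl), COCCl
Why: Williamson-type O-alkylation of both phenols with the reactive α-chloro ether under amine base should give the bis(MOM) ether and leave the ester untouched.

Step 2
Reactants: 2 methyl 3,5-bis(methoxymethoxy)benzoate
Product: 3 [3,5-bis(methoxymethoxy)phenyl]methanol
Conditions: LiAlH4, THF, 0 °C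
Reagents that add atoms: none
Why: LiAlH4 reduction of the ester should give the benzyl alcohol, the MOM acetals being inert to hydride.

Step 3
Reactants: 3 [3,5-bis(methoxymethoxy)phenyl]methanol
Product: 4 [2,6-dibromo-3,5-bis(methoxymethoxy)phenyl]methanol
Conditions: NBS (2.1 equiv), MeCN, 0 °C → rt, dark
Reagents that add atoms: N-bromosuccinimide, O=C1CCC(=O)N1Br
Why: Electrophilic aromatic bromination should take C2 and C6, each ortho to one MOM ether and para to the other and less crowded than C4 between the two ethers, to give the symmetric dibromide.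

Step 4
Reactants: 4 [2,6-dibromo-3,5-bis(methoxymethoxy)phenyl]methanol
Product: 5 {[2,6-dibromo-3,5-bis(methoxymethoxy)phenyl]methoxy}tri(propan-2-yl)silane
Conditions: TIPSCl, imidazole, DMF, rt
Reagents that add atoms: chlorotri(propan-2-yl)silane (TIPSCl), CC(C)[Si](Cl)(C(C)C)C(C)C
Why: Standard silylation of a primary alcohol, with the bulky TIPS group chosen because it should resist both 1,4-silyl migration to an ortho aryllithium and the acidic methanol of step 7.

Step 5
Reactants: 5 {[2,6-dibromo-3,5-bis(methoxymethoxy)phenyl]methoxy}tri(propan-2-yl)silane; 6 prenyl bromide (1-bromo-3-methylbut-2-ene)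
Product: 8 {[2-bromo-3,5-bis(methoxymethoxy)-6-(3-methylbut-2-en-1-yl)phenyl]methoxy}tri(propan-2-yl)silane, via aryllithium 7 (not isolated)
Conditions: n-BuLi (1.05 equiv), THF, −78 °C; CuBr·SMe2 (0.1 equiv), then 6 (1.5 equiv), −78 → 0 °C
Reagents that add atoms: none
Why: Bromine–lithium exchange on the symmetric dibromide (either bromine gives the same aryllithium) followed by copper-catalysed allylic substitution at the primary carbon of prenyl bromide should install the linear prenyl group.

Step 6
Reactants: 8 {[2-bromo-3,5-bis(methoxymethoxy)-6-(3-methylbut-2-en-1-yl)phenyl]methoxy}tri(propan-2-yl)silane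
Product: 10 4,6-bis(methoxymethoxy)-3-(3-methylbut-2-en-1-yl)-2-{[tri(propan-2-yl)silyl]oxymethyl}benzaldehyde, via aryllithium 9 (not isolated)
Conditions: n-BuLi (1.1 equiv), THF, −78 °C; DMF (3 equiv), −78 → 0 °C; aq. NH4Cl
Reagents that add atoms: N,N-dimethylformamide, CN(C)C=O
Why: A second bromine–lithium exchange and Bouveault-type formylation with DMF should place the formyl carbon on the position that becomes C2′.

Step 7
Reactants: 10 4,6-bis(methoxymethoxy)-3-(3-methylbut-2-en-1-yl)-2-{[tri(propan-2-yl)silyl]oxymethyl}benzaldehyde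
Product: 11 {[2-(dimethoxymethyl)-3,5-bis(methoxymethoxy)-6-(3-methylbut-2-en-1-yl)phenyl]methoxy}tri(propan-2-yl)silane
Conditions: HC(OMe)3 (5 equiv), MeOH, PPTS (5 mol%), rt; Et3N quench
Reagents that add atoms: trimethyl orthoformate, COC(OC)OC; methanol, CO
Why: Acid-catalysed acetalisation driven by the orthoformate as water scavenger should mask the C2′ aldehyde at room temperature under acid too mild to cleave aryl MOM ethers or the TIPS ether.

Step 8
Reactants: 11 {[2-(dimethoxymethyl)-3,5-bis(methoxymethoxy)-6-(3-methylbut-2-en-1-yl)phenyl]methoxy}tri(propan-2-yl)silane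
Product: 12 [2-(dimethoxymethyl)-3,5-bis(methoxymethoxy)-6-(3-methylbut-2-en-1-yl)phenyl]methanol
Conditions: TBAF, THF, 0 °C → rt; aq. NaHCO3 work-up, used crude
Reagents that add atoms: none
Why: Fluoride-mediated desilylation under basic conditions should free the benzylic alcohol without touching the acid-labile acetal.

Step 9
Reactants: 12 [2-(dimethoxymethyl)-3,5-bis(methoxymethoxy)-6-(3-methylbut-2-en-1-yl)phenyl]methanol
Product: 13 2-(dimethoxymethyl)-3,5-bis(methoxymethoxy)-6-(3-methylbut-2-en-1-yl)benzaldehyde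
Conditions: MnO2 (activated, excess), CH2Cl2, rt
Reagents that add atoms: none
Why: Neutral heterogeneous MnO2 oxidation of an electron-rich benzylic alcohol should give the aldehyde and avoids the acid that would close the neighbouring acetal onto the free hydroxyl.

Step 10
Reactants: 13 2-(dimethoxymethyl)-3,5-bis(methoxymethoxy)-6-(3-methylbut-2-en-1-yl)benzaldehyde; 14 chloroacetaldehyde dimethyl acetal (2-chloro-1,1-dimethoxyethane)
Product: 16 racemic 1-[2-(dimethoxymethyl)-3,5-bis(methoxymethoxy)-6-(3-methylbut-2-en-1-yl)phenyl]-3-methoxyprop-2-yn-1-ol, via lithium methoxyacetylide 15 (not isolated)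
Conditions: 14 (2 equiv), Et2NH, n-BuLi (6 equiv), THF, 0 °C; then 13, −78 → −20 °C; pH 7 buffer, used crude
Reagents that add atoms: none
Why: Three equivalents of LiNEt2 per acetal convert 14 by two eliminations and a deprotonation into lithium methoxyacetylide, whose 1,2-addition to the non-enolisable aldehyde (acetylide addition) should give the racemic propargylic alcohol.

Step 11
Reactants: 16 racemic 1-[2-(dimethoxymethyl)-3,5-bis(methoxymethoxy)-6-(3-methylbut-2-en-1-yl)phenyl]-3-methoxyprop-2-yn-1-ol
Product: 17 racemic tert-butyl({1-[2-(dimethoxymethyl)-3,5-bis(methoxymethoxy)-6-(3-methylbut-2-en-1-yl)phenyl]-3-methoxyprop-2-yn-1-yl}oxy)dimethylsilane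
Conditions: TBSCl, imidazole, DMAP (cat.), DMF, rt → 40 °C
Reagents that add atoms: tert-butyl(chloro)dimethylsilane (TBSCl), CC(C)(C)[Si](C)(C)Cl
Why: Imidazole-promoted silylation under basic conditions should cap the carbinol, which blocks Meyer–Schuster rearrangement of the ynol ether and cyclisation onto the neighbouring acetal.

Step 12
Reactants: 18 propyne
Product: 19 4,4-dichloro-3-methylcyclobut-2-en-1-one
Conditions: Cl3CCOCl, Zn–Cu couple, Et2O–DME, 0 °C → rt (dry-ice condenser, excess propyne)
Reagents that add atoms: trichloroacetyl chloride, ClC(Cl)(Cl)C(Cl)=O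
Why: Thermal [2+2] cycloaddition of dichloroketene (from zinc dechlorination of the acid chloride) with a terminal alkyne should give the 3-substituted 4,4-dichlorocyclobutenone, the ketene carbonyl carbon bonding to the terminal alkyne carbon.

Step 13
Reactants: 19 4,4-dichloro-3-methylcyclobut-2-en-1-one
Product: 21 2-chloro-3-methylcyclobut-2-en-1-one, via 2,4-dichloro-3-methylcyclobut-2-en-1-one 20 (not isolated)
Conditions: ZnCl2 (0.2 equiv), Et2O, rt; then Zn dust, AcOH, 0 °C → rt; careful distillation
Reagents that add atoms: none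
Why: ZnCl2 promotes the known 1,3-chloride (allylic) shift of 4,4-dichlorocyclobutenones to the conjugated 2,4-dichloro isomer, and zinc in acetic acid should then remove only the sp3 chlorine alpha to the ketone (reductive dehalogenation of an α-halo ketone), the vinylic chlorine being inert.

Step 14
Reactants: 17 racemic tert-butyl({1-[2-(dimethoxymethyl)-3,5-bis(methoxymethoxy)-6-(3-methylbut-2-en-1-yl)phenyl]-3-methoxyprop-2-yn-1-yl}oxy)dimethylsilane; 21 2-chloro-3-methylcyclobut-2-en-1-one
Product: 26 racemic 2-{[tert-butyl(dimethyl)silyl]oxy[2-(dimethoxymethyl)-3,5-bis(methoxymethoxy)-6-(3-methylbut-2-en-1-yl)phenyl]methyl}-4-chloro-3-methoxy-5-methylphenol, via chloro(isopropenyl)ketene 22 (not isolated), via 4-vinylcyclobutenone 23 (not isolated), via dienylketene 24 (not isolated), via cyclohexadienone 25 (not isolated)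
Conditions: 21 (1.5 equiv, in portions), toluene, 80 °C then 110 °C, sealed tube
Reagents that add atoms: none
Why: Heating opens 21 by reversible 4π electrocyclic ring opening to chloro(isopropenyl)ketene 22, which adds across the electron-rich triple bond of 17 in a [2+2] cycloaddition to give 4-vinylcyclobutenone 23. A second 4π opening (chlorine turning outward, isopropenyl inward) gives the (Z)-dienylketene 24, and tautomerisation of the cyclohexadienone 25 formed from it delivers phenol 26. This is the Danheiser benzannulation of a cyclobutenone with an alkoxyalkyne, the chlorine on the ketene carbon being a spectator that makes the ketene more electrophilic. Ring A is closed by thermal 6π electrocyclisation (re-forming C4–C5 between the former ketene carbon and the isopropenyl CH2) after the [2+2] step has made C5–C6 and C1–C2. No stereocenter is created in ring A and the carbinol center stays racemic. The step needs the regiochemistry that puts the carbinol carbon between OH and OMe, which the polarisation of the ynol ether secures because its carbon remote from oxygen is the nucleophile and bonds to the ketene carbonyl carbon, and the ynol ether is a far better ketenophile than the prenyl double bond.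

Step 15
Reactants: 26 racemic 2-{[tert-butyl(dimethyl)silyl]oxy[2-(dimethoxymethyl)-3,5-bis(methoxymethoxy)-6-(3-methylbut-2-en-1-yl)phenyl]methyl}-4-chloro-3-methoxy-5-methylphenol
Product: 27 racemic 6-bromo-2-{[tert-butyl(dimethyl)silyl]oxy[2-(dimethoxymethyl)-3,5-bis(methoxymethoxy)-6-(3-methylbut-2-en-1-yl)phenyl]methyl}-4-chloro-3-methoxy-5-methylphenol
Conditions: NBS (1.0 equiv), i-Pr2NH (0.1 equiv), CH2Cl2, −78 → −40 °C, dark
Reagents that add atoms: N-bromosuccinimide, O=C1CCC(=O)N1Br
Why: Amine-catalysed ortho-bromination of a phenol with NBS should take C4, the only free position of ring A (ortho to the free hydroxyl, para to the methoxy group), much faster at low temperature in a non-polar solvent than the MOM-protected ring B or the prenyl double bond.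

Step 16
Reactants: 27 racemic 6-bromo-2-{[tert-butyl(dimethyl)silyl]oxy[2-(dimethoxymethyl)-3,5-bis(methoxymethoxy)-6-(3-methylbut-2-en-1-yl)phenyl]methyl}-4-chloro-3-methoxy-5-methylphenol
Product: 28 racemic 6-bromo-4-chloro-2-{[2-(dimethoxymethyl)-3,5-bis(methoxymethoxy)-6-(3-methylbut-2-en-1-yl)phenyl](hydroxy)methyl}-3-methoxy-5-methylphenol
Conditions: TBAF (2.2 equiv), THF, 0 °C; pH 7 buffer work-up, used crude
Reagents that add atoms: none
Why: Fluoride-mediated desilylation, assisted by silyl transfer to the neighbouring phenoxide, should free the hindered carbinol under basic conditions that spare the acetal.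

Step 17
Reactants: 28 racemic 6-bromo-4-chloro-2-{[2-(dimethoxymethyl)-3,5-bis(methoxymethoxy)-6-(3-methylbut-2-en-1-yl)phenyl](hydroxy)methyl}-3-methoxy-5-methylphenol
Product: 29 (3-bromo-5-chloro-2-hydroxy-6-methoxy-4-methylphenyl)[2-(dimethoxymethyl)-3,5-bis(methoxymethoxy)-6-(3-methylbut-2-en-1-yl)phenyl]methanone
Conditions: Dess–Martin periodinane, pyridine, CH2Cl2, 0 °C → rt
Reagents that add atoms: none
Why: Dess–Martin oxidation of the hindered diaryl carbinol, buffered with pyridine to protect the acetal, should give the benzophenone and erase the racemic center, the phenol having no free ortho or para position to be oxidised.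

Step 18
Reactants: 29 (3-bromo-5-chloro-2-hydroxy-6-methoxy-4-methylphenyl)[2-(dimethoxymethyl)-3,5-bis(methoxymethoxy)-6-(3-methylbut-2-en-1-yl)phenyl]methanone
Product: 30 Pestalone G, 2-(3-bromo-5-chloro-2-hydroxy-6-methoxy-4-methylbenzoyl)-4,6-dihydroxy-3-(3-methylbut-2-en-1-yl)benzaldehyde
Conditions: HCl (3 M aq.), THF, 45 °C
Reagents that add atoms: water, O
Why: Acid-catalysed acetal hydrolysis should cleave the dimethyl acetal and both MOM ethers in one operation under conditions mild enough that the prenyl group ortho to the new C5′ phenol does not cyclise to a chroman.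

**Compound list**

1 | methyl 3,5-dihydroxybenzoate | COC(=O)c1cc(O)cc(O)c1 | starting material
2 | methyl 3,5-bis(methoxymethoxy)benzoate | COC(=O)c1cc(OCOC)cc(OCOC)c1 | intermediate
3 | [3,5-bis(methoxymethoxy)phenyl]methanol | OCc1cc(OCOC)cc(OCOC)c1 | intermediate
4 | [2,6-dibromo-3,5-bis(methoxymethoxy)phenyl]methanol | OCc1c(Br)c(OCOC)cc(OCOC)c1Br | intermediate
5 | {[2,6-dibromo-3,5-bis(methoxymethoxy)phenyl]methoxy}tri(propan-2-yl)silane | Brc1c(OCOC)cc(OCOC)c(Br)c1CO[Si](C(C)C)(C(C)C)C(C)C | intermediate
6 | prenyl bromide (1-bromo-3-methylbut-2-ene) | CC(C)=CCBr | starting material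
7 | {3-bromo-4,6-bis(methoxymethoxy)-2-[(triisopropylsilyloxy)methyl]phenyl}lithium | [Li]c1c(OCOC)cc(OCOC)c(Br)c1CO[Si](C(C)C)(C(C)C)C(C)C | intermediate (not isolated)
8 | {[2-bromo-3,5-bis(methoxymethoxy)-6-(3-methylbut-2-en-1-yl)phenyl]methoxy}tri(propan-2-yl)silane | Brc1c(OCOC)cc(OCOC)c(CC=C(C)C)c1CO[Si](C(C)C)(C(C)C)C(C)C | intermediate
9 | {4,6-bis(methoxymethoxy)-3-(3-methylbut-2-en-1-yl)-2-[(triisopropylsilyloxy)methyl]phenyl}lithium | [Li]c1c(OCOC)cc(OCOC)c(CC=C(C)C)c1CO[Si](C(C)C)(C(C)C)C(C)C | intermediate (not isolated)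
10 | 4,6-bis(methoxymethoxy)-3-(3-methylbut-2-en-1-yl)-2-{[tri(propan-2-yl)silyl]oxymethyl}benzaldehyde | O=Cc1c(OCOC)cc(OCOC)c(CC=C(C)C)c1CO[Si](C(C)C)(C(C)C)C(C)C | intermediate
11 | {[2-(dimethoxymethyl)-3,5-bis(methoxymethoxy)-6-(3-methylbut-2-en-1-yl)phenyl]methoxy}tri(propan-2-yl)silane | COC(OC)c1c(CO[Si](C(C)C)(C(C)C)C(C)C)c(CC=C(C)C)c(OCOC)cc1OCOC | intermediate
12 | [2-(dimethoxymethyl)-3,5-bis(methoxymethoxy)-6-(3-methylbut-2-en-1-yl)phenyl]methanol | COC(OC)c1c(CO)c(CC=C(C)C)c(OCOC)cc1OCOC | intermediate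
13 | 2-(dimethoxymethyl)-3,5-bis(methoxymethoxy)-6-(3-methylbut-2-en-1-yl)benzaldehyde | O=Cc1c(C(OC)OC)c(OCOC)cc(OCOC)c1CC=C(C)C | intermediate
14 | chloroacetaldehyde dimethyl acetal (2-chloro-1,1-dimethoxyethane) | COC(CCl)OC | starting material
15 | lithium methoxyacetylide | [Li]C#COC | intermediate (not isolated)
16 | racemic 1-[2-(dimethoxymethyl)-3,5-bis(methoxymethoxy)-6-(3-methylbut-2-en-1-yl)phenyl]-3-methoxyprop-2-yn-1-ol | COC#CC(O)c1c(C(OC)OC)c(OCOC)cc(OCOC)c1CC=C(C)C | intermediate
17 | racemic tert-butyl({1-[2-(dimethoxymethyl)-3,5-bis(methoxymethoxy)-6-(3-methylbut-2-en-1-yl)phenyl]-3-methoxyprop-2-yn-1-yl}oxy)dimethylsilane | COC#CC(O[Si](C)(C)C(C)(C)C)c1c(C(OC)OC)c(OCOC)cc(OCOC)c1CC=C(C)C | intermediate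
18 | propyne | CC#C | starting material
19 | 4,4-dichloro-3-methylcyclobut-2-en-1-one | O=C1C=C(C)C1(Cl)Cl | intermediate
20 | racemic 2,4-dichloro-3-methylcyclobut-2-en-1-one | O=C1C(Cl)=C(C)C1Cl | intermediate (not isolated)
21 | 2-chloro-3-methylcyclobut-2-en-1-one | O=C1CC(C)=C1Cl | intermediate
22 | chloro(isopropenyl)ketene (2-chloro-3-methylbuta-1,3-dien-1-one) | O=C=C(Cl)C(C)=C | intermediate (not isolated)
23 | 2-{[tert-butyl(dimethyl)silyl]oxy[2-(dimethoxymethyl)-3,5-bis(methoxymethoxy)-6-(3-methylbut-2-en-1-yl)phenyl]methyl}-4-chloro-3-methoxy-4-(prop-1-en-2-yl)cyclobut-2-en-1-one (racemic, mixture of diastereomers) | O=C1C(C(O[Si](C)(C)C(C)(C)C)c2c(C(OC)OC)c(OCOC)cc(OCOC)c2CC=C(C)C)=C(OC)C1(Cl)C(C)=C | intermediate (not isolated)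
24 | racemic (3Z)-2-{[tert-butyl(dimethyl)silyl]oxy[2-(dimethoxymethyl)-3,5-bis(methoxymethoxy)-6-(3-methylbut-2-en-1-yl)phenyl]methyl}-4-chloro-3-methoxy-5-methylhexa-1,3,5-trien-1-one | O=C=C(C(O[Si](C)(C)C(C)(C)C)c1c(C(OC)OC)c(OCOC)cc(OCOC)c1CC=C(C)C)/C(OC)=C(Cl)\C(C)=C | intermediate (not isolated)
25 | racemic 2-{[tert-butyl(dimethyl)silyl]oxy[2-(dimethoxymethyl)-3,5-bis(methoxymethoxy)-6-(3-methylbut-2-en-1-yl)phenyl]methyl}-4-chloro-3-methoxy-5-methylcyclohexa-2,4-dien-1-one | O=C1CC(C)=C(Cl)C(OC)=C1C(O[Si](C)(C)C(C)(C)C)c1c(C(OC)OC)c(OCOC)cc(OCOC)c1CC=C(C)C | intermediate (not isolated)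
26 | racemic 2-{[tert-butyl(dimethyl)silyl]oxy[2-(dimethoxymethyl)-3,5-bis(methoxymethoxy)-6-(3-methylbut-2-en-1-yl)phenyl]methyl}-4-chloro-3-methoxy-5-methylphenol | COc1c(Cl)c(C)cc(O)c1C(O[Si](C)(C)C(C)(C)C)c1c(C(OC)OC)c(OCOC)cc(OCOC)c1CC=C(C)C | intermediate
27 | racemic 6-bromo-2-{[tert-butyl(dimethyl)silyl]oxy[2-(dimethoxymethyl)-3,5-bis(methoxymethoxy)-6-(3-methylbut-2-en-1-yl)phenyl]methyl}-4-chloro-3-methoxy-5-methylphenol | COc1c(Cl)c(C)c(Br)c(O)c1C(O[Si](C)(C)C(C)(C)C)c1c(C(OC)OC)c(OCOC)cc(OCOC)c1CC=C(C)C | intermediate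
28 | racemic 6-bromo-4-chloro-2-{[2-(dimethoxymethyl)-3,5-bis(methoxymethoxy)-6-(3-methylbut-2-en-1-yl)phenyl](hydroxy)methyl}-3-methoxy-5-methylphenol | COc1c(Cl)c(C)c(Br)c(O)c1C(O)c1c(C(OC)OC)c(OCOC)cc(OCOC)c1CC=C(C)C | intermediate
29 | (3-bromo-5-chloro-2-hydroxy-6-methoxy-4-methylphenyl)[2-(dimethoxymethyl)-3,5-bis(methoxymethoxy)-6-(3-methylbut-2-en-1-yl)phenyl]methanone | COc1c(Cl)c(C)c(Br)c(O)c1C(=O)c1c(C(OC)OC)c(OCOC)cc(OCOC)c1CC=C(C)C | intermediate
30 | Pestalone G, 2-(3-bromo-5-chloro-2-hydroxy-6-methoxy-4-methylbenzoyl)-4,6-dihydroxy-3-(3-methylbut-2-en-1-yl)benzaldehyde | COc1c(Cl)c(C)c(Br)c(O)c1C(=O)c1c(C=O)c(O)cc(O)c1CC=C(C)C | target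

**Step count**

Total: 18 steps. Longest linear sequence: 16 steps (steps 1–11, then 14–18); the cyclobutenone branch is steps 12–13.

**Steps most likely to fail**

Step 14. The [2+2] addition at the congested alkyne carbon may be slow, so that the ketene is consumed by dimerisation or by acylating the product phenol, or the silylated ynol ether may break down at the temperature needed to open 21. The fallback sets out from 17 and comes back at 26, and makes the ketene without the cyclobutenone. 3-Methylbut-2-enoic acid is chlorinated (Cl2, CH2Cl2, 0 °C) to 2,3-dichloro-3-methylbutanoic acid F1. KOH in ethanol removes HCl to give 2-chloro-3-methylbut-2-enoic acid F2, and (COCl)2 with catalytic DMF gives 2-chloro-3-methylbut-2-enoyl chloride F3. Slow addition of F3 to 17 and Et3N in CH2Cl2 at 0–25 °C should generate ketene 22 by 1,4-dehydrochlorination and trap it as 23 well below the temperature of the main route. Warming 23 in toluene at 80 °C should then carry the cascade through 24 and 25 to 26.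

Step 13. The allylic chloride shift may be incomplete before reduction, or reduction may go too far, leaving the chlorine-free cyclobutenone as a volatile contaminant that is hard to separate. The fallback sets out from 19 and comes back at 21. Complete dechlorination under amine-buffered conditions (Zn, AcOH, TMEDA, EtOH, 0 °C) should give 3-methylcyclobut-2-en-1-one F4. Addition of chlorine across the enone double bond (Cl2, CH2Cl2, −78 °C) should give 2,3-dichloro-3-methylcyclobutan-1-one F5 as a mixture of diastereomers. Et3N should then remove HCl by loss of the more acidic C2 proton and the C3 chloride (α-halogenation of an enone by addition–elimination) to give 21.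

Step 15. Electrophilic bromine may attack the prenyl double bond or C4′ of ring B instead of, or as well as, C4 of ring A. The fallback sets out from 26 and comes back at 29, and moves the halogenation to the benzophenone stage. TBAF in THF should give racemic 4-chloro-2-{[2-(dimethoxymethyl)-3,5-bis(methoxymethoxy)-6-(3-methylbut-2-en-1-yl)phenyl](hydroxy)methyl}-3-methoxy-5-methylphenol F6. Dess–Martin periodinane with pyridine should give (3-chloro-6-hydroxy-2-methoxy-4-methylphenyl)[2-(dimethoxymethyl)-3,5-bis(methoxymethoxy)-6-(3-methylbut-2-en-1-yl)phenyl]methanone F7. In F7 the ketone draws electron density from ring B (C4′ is para to the acyl carbon), while C4 of ring A is meta to it and still activated by OH and OMe. Bromination of F7 with NBS and catalytic i-Pr2NH in CH2Cl2 at low temperature should therefore be more selective for ring A and gives 29.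

**Further compounds**

F1 | step 14 | 2,3-dichloro-3-methylbutanoic acid (racemic) | CC(C)(Cl)C(Cl)C(=O)O
F2 | step 14 | 2-chloro-3-methylbut-2-enoic acid | CC(C)=C(Cl)C(=O)O
F3 | step 14 | 2-chloro-3-methylbut-2-enoyl chloride | CC(C)=C(Cl)C(Cl)=O
F4 | step 13 | 3-methylcyclobut-2-en-1-one | CC1=CC(=O)C1
F5 | step 13 | 2,3-dichloro-3-methylcyclobutan-1-one (racemic, mixture of diastereomers) | CC1(Cl)CC(=O)C1Cl
F6 | step 15 | racemic 4-chloro-2-{[2-(dimethoxymethyl)-3,5-bis(methoxymethoxy)-6-(3-methylbut-2-en-1-yl)phenyl](hydroxy)methyl}-3-methoxy-5-methylphenol | COc1c(Cl)c(C)cc(O)c1C(O)c1c(C(OC)OC)c(OCOC)cc(OCOC)c1CC=C(C)C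
F7 | step 15 | (3-chloro-6-hydroxy-2-methoxy-4-methylphenyl)[2-(dimethoxymethyl)-3,5-bis(methoxymethoxy)-6-(3-methylbut-2-en-1-yl)phenyl]methanone | COc1c(Cl)c(C)cc(O)c1C(=O)c1c(C(OC)OC)c(OCOC)cc(OCOC)c1CC=C(C)C
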